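Ring A is disconnected at C3'–C4' and C1'–C2'. Four of its carbons (C4', C5', methoxy-bearing C6', C1') and the cinnamoyl carbonyl are already present in 5,6-dehydrokawain; C3' and C2' are the α-carbon and carbonyl of a chain ester that carries both stereocentres (C3, C5). In one operation the ester enolate is acylated by the pyranone carbonyl, the heterocycle opens, and a Dieckmann-type Claisen closure aromatises to the fully substituted acylphloroglucinol, so ring A needs no later alkylation, acylation or selective O-methylation. The precursor, methyl (3S,5S)-3-(4-silyloxystyryl)-5-silyloxy-7-phenylheptanoate, arises from trans-selective alkenyl cuprate addition to an (S)-6-phenethyl dihydropyranone, methanolysis and silylation.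

Key step: step 8

Remark: 5,6-dehydrokawain and 4-(tert-butyldimethylsilyloxy)benzaldehyde are taken as catalogue compounds; since basic methanolysis is expected to strip the aryl silyl ether, phenol and carbinol are silylated together after ring opening, both as TBS ethers.

Step 1
Reactants: 1 3-phenylpropanal
Product: 2 (3S)-1-phenylhex-5-en-3-ol
Conditions: (R)-BINOL (20 mol%), Ti(OiPr)4 (10 mol%), 4 Å MS, allyltributylstannane, CH2Cl2, −20 °C; aq. NaHCO3
Reagents that add atoms: allyltributylstannane, C=CC[Sn](CCCC)(CCCC)CCCC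
Why: Keck asymmetric allylation, in which the (R)-BINOL–titanium Lewis acid shields one aldehyde face so that the allylstannane should deliver the (S)-carbinol (C5 of the target), the sense established for unbranched aliphatic aldehydes.

Step 2
Reactants: 2 (3S)-1-phenylhex-5-en-3-ol; 3 acryloyl chloride
Product: 4 (3S)-1-phenylhex-5-en-3-yl prop-2-enoate
Conditions: Et3N, DMAP (cat.), CH2Cl2, 0 °C
Reagents that add atoms: none
Why: DMAP-catalysed O-acylation of a secondary alcohol with an acid chloride, which does not touch the stereocentre.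

Step 3
Reactants: 4 (3S)-1-phenylhex-5-en-3-yl prop-2-enoate
Product: 5 (6S)-6-(2-phenylethyl)-5,6-dihydro-2H-pyran-2-one
Conditions: second-generation Grubbs catalyst (3 mol%), CH2Cl2 (0.01 M), 40 °C
Reagents that add atoms: none
Why: Ring-closing metathesis of the acrylate with the terminal alkene closes the six-membered unsaturated lactone with loss of ethene, remote from the stereocentre.

Step 4
Reactants: 6 4-(tert-butyldimethylsilyloxy)benzaldehyde
Product: 7 tert-butyl{4-[(E)-2-iodovinyl]phenoxy}dimethylsilane
Conditions: CrCl2 (6 equiv), CHI3 (2 equiv), THF, 0 °C to rt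
Reagents that add atoms: iodoform, IC(I)I
Why: Takai olefination, in which the geminal dichromium species from iodoform adds to the aromatic aldehyde and eliminates to give mainly the (E)-iodoalkene under neutral conditions that spare the aryl silyl ether.

Step 5
Reactants: 7 tert-butyl{4-[(E)-2-iodovinyl]phenoxy}dimethylsilane; 5 (6S)-6-(2-phenylethyl)-5,6-dihydro-2H-pyran-2-one
Product: 10 (4S,6S)-4-{(E)-2-[4-(tert-butyldimethylsilyloxy)phenyl]vinyl}-6-(2-phenylethyl)tetrahydro-2H-pyran-2-one, via alkenyllithium 8 (not isolated), via lithium dialkenylcuprate 9 (not isolated)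
Conditions: 7 (3 equiv), t-BuLi (6 equiv), Et2O, −78 °C; CuBr·SMe2 (1.5 equiv), −78 to −40 °C; 5, −78 to −30 °C; aq. NH4Cl
Reagents that add atoms: none
Why: Iodine–lithium exchange with retention of alkene geometry, then Gilman cuprate conjugate addition to the unsaturated δ-lactone, where the alkenyl group should enter axially on the half-chair face opposite the pseudo-equatorial C6 phenethyl group and so set C4 trans to C6 (C3 of the target).

Step 6
Reactants: 10 (4S,6S)-4-{(E)-2-[4-(tert-butyldimethylsilyloxy)phenyl]vinyl}-6-(2-phenylethyl)tetrahydro-2H-pyran-2-one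
Product: 11 methyl (3S,5S)-5-hydroxy-3-[(E)-2-(4-hydroxyphenyl)vinyl]-7-phenylheptanoate
Conditions: K2CO3 (1.5 equiv), MeOH, 0 °C to rt; pH 7 buffer, extraction, concentration below 25 °C, used at once
Reagents that add atoms: methanol, CO
Why: Base-catalysed transesterification (lactone methanolysis) is driven to the open hydroxy ester by methanol as solvent, the base-labile aryl silyl ether is cleaved at the same time, and neither stereocentre is epimerisable.

Step 7
Reactants: 11 methyl (3S,5S)-5-hydroxy-3-[(E)-2-(4-hydroxyphenyl)vinyl]-7-phenylheptanoate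
Product: 12 methyl (3S,5S)-5-(tert-butyldimethylsilyloxy)-3-{(E)-2-[4-(tert-butyldimethylsilyloxy)phenyl]vinyl}-7-phenylheptanoate
Conditions: TBSOTf (2.6 equiv), 2,6-lutidine, CH2Cl2, −78 to 0 °C
Reagents that add atoms: tert-butyldimethylsilyl trifluoromethanesulfonate, CC(C)(C)[Si](C)(C)OS(=O)(=O)C(F)(F)F
Why: Silyl triflate silylation of the phenol and the secondary alcohol at −78 °C should be fast enough to outrun re-lactonisation of the δ-hydroxy ester.

Step 8
Reactants: 12 methyl (3S,5S)-5-(tert-butyldimethylsilyloxy)-3-{(E)-2-[4-(tert-butyldimethylsilyloxy)phenyl]vinyl}-7-phenylheptanoate; 13 4-methoxy-6-[(E)-2-phenylvinyl]-2H-pyran-2-one (5,6-dehydrokawain)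
Product: 15 (2E)-1-{3-[(1E,3R,5S)-5-(tert-butyldimethylsilyloxy)-1-[4-(tert-butyldimethylsilyloxy)phenyl]-7-phenylhept-1-en-3-yl]-2,4-dihydroxy-6-methoxyphenyl}-3-phenylprop-2-en-1-one (bis-TBS ether of alpinnanin C), via open-chain keto ester 14 (not isolated)
Conditions: LDA (1.0 equiv), THF, −78 °C; 13 (1.1 equiv), −78 to −40 °C; LiHMDS (2.5 equiv), −40 °C to rt; AcOH, 0 °C
Reagents that add atoms: none
Why: Proposed new method: the lithium enolate of 12 is expected to add to the lactone carbonyl (C2) of 13, forming the C3'–C4' bond, and the tetrahedral adduct to collapse by expelling the ring oxygen as a dienolate, which leaves open-chain 14 as its keto ester enolate; LiHMDS then removes a proton from the CH2 between the styryl ketone and the enol ether (former pyranone C5), this carbon attacks the ester carbonyl to form the C1'–C2' bond, methoxide leaves and the cyclic trione enolises to the arene. The closest known reaction types are the addition of ester-stabilised carbanions to the carbonyl of 4-methoxy-2-pyranones with ring opening and the base-mediated Claisen cyclisation of 3,5,7-tricarbonyl esters to acylphloroglucinols, so only their combination in one flask with an external ester is new. Ring A closes in a 6-(enolexo)-exo-trig Dieckmann-type Claisen mode, which is geometrically possible because the enol ether of 14 inherits the cis arrangement of the pyranone C3=C4 bond. No stereocentre is created, and the chain centres survive because C3 is β to the enolate, has no leaving group and is not acidified, while C5 is a silyl ether. The step requires 1,2-attack at the lactone carbonyl instead of 1,6- or 1,8-conjugate addition, which a hard lithium enolate in THF at −78 °C without polar additives should favour because C4 and C6 of 13 are deactivated by their oxygen donors. It also requires the Claisen closure to outrun aldol and lactonisation paths, which the substrate secures because an aldol adduct cannot aromatise at the chain-bearing C3' and the methylated C6' oxygen cannot lactonise.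

Step 9
Reactants: 15 bis-TBS ether of alpinnanin C
Product: 16 (2E)-1-{2,4-dihydroxy-3-[(1E,3R,5S)-5-hydroxy-1-(4-hydroxyphenyl)-7-phenylhept-1-en-3-yl]-6-methoxyphenyl}-3-phenylprop-2-en-1-one (alpinnanin C)
Conditions: HF·pyridine, pyridine, THF, 0 °C to rt
Reagents that add atoms: none
Why: Fluoride-mediated Si–O cleavage under buffered, non-basic conditions should remove both silyl ethers without forming the phenoxides that promote chalcone-to-flavanone cyclisation.

Compound list
1 | 3-phenylpropanal | O=CCCc1ccccc1 | starting material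
2 | (3S)-1-phenylhex-5-en-3-ol | C=CC[C@@H](O)CCc1ccccc1 | intermediate
3 | acryloyl chloride | C=CC(=O)Cl | starting material
4 | (3S)-1-phenylhex-5-en-3-yl prop-2-enoate | C=CC[C@@H](OC(=O)C=C)CCc1ccccc1 | intermediate
5 | (6S)-6-(2-phenylethyl)-5,6-dihydro-2H-pyran-2-one | O=C1C=CC[C@H](CCc2ccccc2)O1 | intermediate
6 | 4-(tert-butyldimethylsilyloxy)benzaldehyde | O=Cc1ccc(O[Si](C)(C)C(C)(C)C)cc1 | starting material
7 | tert-butyl{4-[(E)-2-iodovinyl]phenoxy}dimethylsilane | I/C=C/c1ccc(O[Si](C)(C)C(C)(C)C)cc1 | intermediate
8 | (E)-2-[4-(tert-butyldimethylsilyloxy)phenyl]vinyllithium | [Li]/C=C/c1ccc(O[Si](C)(C)C(C)(C)C)cc1 | intermediate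
9 | lithium bis{(E)-2-[4-(tert-butyldimethylsilyloxy)phenyl]vinyl}cuprate | [Li+].CC(C)(C)[Si](C)(C)Oc1ccc(/C=C/[Cu-]/C=C/c2ccc(O[Si](C)(C)C(C)(C)C)cc2)cc1 | intermediate
10 | (4S,6S)-4-{(E)-2-[4-(tert-butyldimethylsilyloxy)phenyl]vinyl}-6-(2-phenylethyl)tetrahydro-2H-pyran-2-one (4,6-trans) | O=C1C[C@@H](/C=C/c2ccc(O[Si](C)(C)C(C)(C)C)cc2)C[C@H](CCc2ccccc2)O1 | intermediate
11 | methyl (3S,5S)-5-hydroxy-3-[(E)-2-(4-hydroxyphenyl)vinyl]-7-phenylheptanoate | COC(=O)C[C@@H](/C=C/c1ccc(O)cc1)C[C@@H](O)CCc1ccccc1 | intermediate
12 | methyl (3S,5S)-5-(tert-butyldimethylsilyloxy)-3-{(E)-2-[4-(tert-butyldimethylsilyloxy)phenyl]vinyl}-7-phenylheptanoate | COC(=O)C[C@@H](/C=C/c1ccc(O[Si](C)(C)C(C)(C)C)cc1)C[C@@H](O[Si](C)(C)C(C)(C)C)CCc1ccccc1 | intermediate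
13 | 4-methoxy-6-[(E)-2-phenylvinyl]-2H-pyran-2-one (5,6-dehydrokawain) | COC1=CC(=O)OC(/C=C/c2ccccc2)=C1 | starting material
14 | methyl (4E,8E)-5-methoxy-3,7-dioxo-9-phenyl-2-[(1E,5S)-5-(tert-butyldimethylsilyloxy)-1-[4-(tert-butyldimethylsilyloxy)phenyl]-7-phenylhept-1-en-3-yl]nona-4,8-dienoate (chain stereocentres as in 12; C2 epimers and enol forms) | COC(=O)C([C@@H](/C=C/c1ccc(O[Si](C)(C)C(C)(C)C)cc1)C[C@@H](O[Si](C)(C)C(C)(C)C)CCc1ccccc1)C(=O)/C=C(/OC)CC(=O)/C=C/c1ccccc1 | intermediate
15 | (2E)-1-{3-[(1E,3R,5S)-5-(tert-butyldimethylsilyloxy)-1-[4-(tert-butyldimethylsilyloxy)phenyl]-7-phenylhept-1-en-3-yl]-2,4-dihydroxy-6-methoxyphenyl}-3-phenylprop-2-en-1-one (bis-TBS ether of alpinnanin C) | COc1cc(O)c([C@@H](/C=C/c2ccc(O[Si](C)(C)C(C)(C)C)cc2)C[C@@H](O[Si](C)(C)C(C)(C)C)CCc2ccccc2)c(O)c1C(=O)/C=C/c1ccccc1 | intermediate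
16 | alpinnanin C, (2E)-1-{2,4-dihydroxy-3-[(1E,3R,5S)-5-hydroxy-1-(4-hydroxyphenyl)-7-phenylhept-1-en-3-yl]-6-methoxyphenyl}-3-phenylprop-2-en-1-one | COc1cc(O)c([C@@H](/C=C/c2ccc(O)cc2)C[C@@H](O)CCc2ccccc2)c(O)c1C(=O)/C=C/c1ccccc1 | target

Total step count: 9. Longest linear sequence: 8 steps (steps 1, 2, 3, 5, 6, 7, 8, 9 from 3-phenylpropanal); step 4 is a one-step branch.

Steps most likely to fail

Step 8 (proposed new method). The enolate may add in conjugate fashion to C6 or to the styryl terminus of the pyranone instead of its carbonyl, or the sequence may stall after the first acylation because the keto ester enolate resists ring closure. The fallback makes the same two bonds stepwise with known carbonyl chemistry; it sets out from 12 and comes back at 14, then 15. The lithium enolate of 12 (LDA, THF, −78 °C) is C-acylated with the known reagent (E)-3-methoxybut-2-enoyl chloride (CO/C(C)=C/C(Cl)=O) in a crossed Claisen acylation to give β-keto ester F1. Treatment of F1 with LDA (2.2 equiv) should give the dianion whose second charge sits on the γ-methyl group of the β-methoxy enone, and acylation of that terminus with N-methoxy-N-methylcinnamamide gives 14, now isolated. Compound 14 is then cyclised in a separate operation with Mg(OMe)2 in MeOH or LiHMDS in THF, the established Claisen cyclisation of 3,5,7-tricarbonyl esters to acylphloroglucinols, to deliver 15.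

Step 6. The hydroxy ester may close back to the lactone during neutralisation, concentration or silylation. The fallback opens the ring irreversibly; it sets out from 10 and comes back at 12. Saponification with LiOH in THF/H2O opens the lactone and removes the aryl silyl group, giving lithium carboxylate F2. Without acidification the dried salt is silylated on all three oxygens (TBSCl, imidazole, DMF) to tris-silyl compound F3. The silyl ester alone is hydrolysed with AcOH/THF/H2O to carboxylic acid F4, which TMSCHN2 in toluene/MeOH methylates to 12.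

Step 5. Iodine–lithium exchange may be incomplete, the alkenyl cuprate may decay thermally, or 1,2-addition and erosion of the trans/cis ratio may intervene. The fallback replaces the stoichiometric organocopper reagent by a catalytic organoboron addition; it sets out from 7 (with 5) and comes back at 10. Alkenyllithium 8 is trapped with 2-isopropoxy-4,4,5,5-tetramethyl-1,3,2-dioxaborolane to give pinacol boronate F5. F5 adds to 5 in a Rh-catalysed Hayashi–Miyaura 1,4-addition ([Rh(cod)OH]2, dioxane/H2O, 40 °C). The alkenylrhodium species is again expected to enter anti to the C6 substituent, and a chiral diphosphine matched to that bias can reinforce it.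

Further compounds
F1 | step 8 | methyl (4E)-5-methoxy-3-oxo-2-[(1E,5S)-5-(tert-butyldimethylsilyloxy)-1-[4-(tert-butyldimethylsilyloxy)phenyl]-7-phenylhept-1-en-3-yl]hex-4-enoate (chain stereocentres as in 12) | COC(=O)C([C@@H](/C=C/c1ccc(O[Si](C)(C)C(C)(C)C)cc1)C[C@@H](O[Si](C)(C)C(C)(C)C)CCc1ccccc1)C(=O)/C=C(/OC)C
F2 | step 6 | lithium (3S,5S)-5-hydroxy-3-[(E)-2-(4-hydroxyphenyl)vinyl]-7-phenylheptanoate | [Li+].[O-]C(=O)C[C@@H](/C=C/c1ccc(O)cc1)C[C@@H](O)CCc1ccccc1
F3 | step 6 | tert-butyldimethylsilyl (3S,5S)-5-(tert-butyldimethylsilyloxy)-3-{(E)-2-[4-(tert-butyldimethylsilyloxy)phenyl]vinyl}-7-phenylheptanoate | CC(C)(C)[Si](C)(C)OC(=O)C[C@@H](/C=C/c1ccc(O[Si](C)(C)C(C)(C)C)cc1)C[C@@H](O[Si](C)(C)C(C)(C)C)CCc1ccccc1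
F4 | step 6 | (3S,5S)-5-(tert-butyldimethylsilyloxy)-3-{(E)-2-[4-(tert-butyldimethylsilyloxy)phenyl]vinyl}-7-phenylheptanoic acid | OC(=O)C[C@@H](/C=C/c1ccc(O[Si](C)(C)C(C)(C)C)cc1)C[C@@H](O[Si](C)(C)C(C)(C)C)CCc1ccccc1
F5 | step 5 | tert-butyldimethyl{4-[(E)-2-(4,4,5,5-tetramethyl-1,3,2-dioxaborolan-2-yl)vinyl]phenoxy}silane | CC1(C)OB(/C=C/c2ccc(O[Si](C)(C)C(C)(C)C)cc2)OC1(C)C
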